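Locants: rings A/B = 2-oxabicyclo[3.3.0]octan-3-one (C1–C8, C7 = spiro carbon); ring C = cyclohexene C1′(=C7)–C6′, with C2′ (bears CH2O), C3′ (=CH), C4′ and C5′ (carbinols), C6′ (CHCH3).
Retrosynthesis: take off the angelate and the exo-methylene; trace C6′–CH3, C5′–OH and C4′–OH back to a spiro cyclohexa-2′,5′-dien-4′-one; cut ring C at C2′=C3′ and C5′–C6′, which releases acetone (C3′–C4′–C5′) and a 7-acyl-7-formyl lactone.
Enabling feature: the quaternary spiro carbon C7 carries C2′ at ketone level and C6′ at aldehyde level, and C3′–C4′(O)–C5′ between them is an acetone unit, so ring C is the double aldol condensation product of acetone with a non-enolisable 1,3-dicarbonyl.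
Forward: rings A/B come from the enantiopure lactone 1; C7 is made quaternary and dressed as keto-aldehyde 5; ring C is closed on it in one (3+3) operation; CH3, OH and OH are then added to ring C; the exo-methylene and the angelate come last.
Stereochemistry: C1/C5 from 1; C7 by convex-face attack on the cis-fused bicycle; C6′ by the chiral copper catalyst; C5′ anti to that methyl (Rubottom); C4′ by hydroxyl-directed hydride delivery; the Z ester from angelic acid.

Key step: step 5

Remark: exo means the convex face of the bicycle (anti to the lactone ring); hydroformylation of 1 is assumed to place the formyl group on C7, the alkene carbon remote from the ring-fusion carbon C5.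

Step 1
Reactants: 1 (1R,5S)-2-oxabicyclo[3.3.0]oct-6-en-3-one
Product: 2 (1R,5R)-3-oxo-2-oxabicyclo[3.3.0]octane-7-carbaldehyde (C7 epimers)
Conditions: Rh(acac)(CO)2 (1 mol %), P(OC6H3-2,4-tBu2)3 (4 mol %), CO/H2 (1:1, 20 bar), toluene, 70 °C
Reagents that add atoms: carbon monoxide, [C-]#[O+]
Why: Rhodium-catalysed hydroformylation should add H and CHO across C6=C7 from the convex face with the formyl group on the less hindered C7; the C7 configuration does not matter because this centre is enolised in step 2.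

Step 2
Reactants: 2 (1R,5R)-3-oxo-2-oxabicyclo[3.3.0]octane-7-carbaldehyde
Product: 3 (1R,5R,7R)-7-(hydroxymethyl)-3-oxo-2-oxabicyclo[3.3.0]octane-7-carbaldehyde
Conditions: aq. CH2O (37 %), Et3N (20 mol %), THF, 50 °C
Reagents that add atoms: formaldehyde, C=O
Why: Amine-mediated crossed aldol (Tollens-type α-hydroxymethylation of an α-branched aldehyde): formaldehyde should attack the C7 enol on the convex face, so CH2OH ends exo and CHO endo, which fixes the future spiro centre.

Step 3
Reactants: 3 (1R,5R,7R)-7-(hydroxymethyl)-3-oxo-2-oxabicyclo[3.3.0]octane-7-carbaldehyde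
Product: 4 (1R,5R,7R)-7-[2-(benzyloxy)-1-hydroxyethyl]-7-(hydroxymethyl)-2-oxabicyclo[3.3.0]octan-3-one (carbinol epimers)
Conditions: BnOCH2Cl, SmI2, THF, 0 °C to rt
Reagents that add atoms: benzyl chloromethyl ether, ClCOCc1ccccc1
Why: Samarium Barbier alkoxymethylation: SmI2 reduces the chloromethyl ether to a benzyloxymethyl-samarium species that adds to the aldehyde while lactone and free hydroxyl are inert; the new carbinol centre is oxidised in step 4.

Step 4
Reactants: 4 (1R,5R,7R)-7-[2-(benzyloxy)-1-hydroxyethyl]-7-(hydroxymethyl)-2-oxabicyclo[3.3.0]octan-3-one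
Product: 5 (1R,5R,7R)-7-[(benzyloxy)acetyl]-3-oxo-2-oxabicyclo[3.3.0]octane-7-carbaldehyde
Conditions: Dess–Martin periodinane, CH2Cl2, rt
Reagents that add atoms: none
Why: Dess–Martin oxidation should convert the secondary carbinol into the ketone and the neopentyl CH2OH into the aldehyde in one operation, and the quaternary C7 has no hydrogen to epimerise.

Step 5
Reactants: 5 (1R,5R,7R)-7-[(benzyloxy)acetyl]-3-oxo-2-oxabicyclo[3.3.0]octane-7-carbaldehyde; 6 acetone
Product: 9 (1R,5R,7R)-2′-[(benzyloxy)methyl]spiro[2-oxabicyclo[3.3.0]octane-7,1′-cyclohexa-2′,5′-diene]-3,4′-dione, via aldol adduct 7 (not isolated), via ketol 8 (not isolated)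
Conditions: acetone (excess), pyrrolidine (30 mol %), AcOH (30 mol %), toluene, 70 °C
Reagents that add atoms: none
Why: Proposed new method: the pyrrolidine enamine of acetone adds to the formyl group of 5 (the most electrophilic carbonyl) to give 7 and so forms C5′–C6′, the enamine of the resulting methyl ketone then attacks the benzyloxymethyl ketone on the same quaternary carbon to give 8 and so forms C2′–C3′, and two E1cB dehydrations deliver the cross-conjugated dienone. The closest known reaction type is the amine-catalysed aldol condensation of Robinson and Hajos–Parrish cyclisations and the double aldol cyclocondensation of dicarbonyl compounds with ketones; its use as a (3+3) annulation of acetone onto a non-enolisable 2-acyl-2-formyl unit is the untested part. Ring C closes by a 6-(enolendo)-exo-trig aldol addition. No lasting stereocentre is created, since both carbinol carbons become sp2 and the spiro centre C7 was set in step 2. The step needs enamine formation at the unhindered methyl ketone instead of enolisation of the benzyloxymethyl ketone, which would close the isomeric 2-benzyloxy-cyclohexenone; a secondary amine cannot condense with the neopentyl ketone, and the quaternary carbon blocks every other enolisation. An (E)-enone from early dehydration should return to the productive path by reversible conjugate addition of the amine, the dienone being the thermodynamic sink.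

Step 6
Reactants: 9 (1R,5R,7R)-2′-[(benzyloxy)methyl]spiro[2-oxabicyclo[3.3.0]octane-7,1′-cyclohexa-2′,5′-diene]-3,4′-dione
Product: 10 (1R,5R,7R,6′S)-2′-[(benzyloxy)methyl]-6′-methylspiro[2-oxabicyclo[3.3.0]octane-7,1′-cyclohex-2′-ene]-3,4′-dione
Conditions: Me2Zn, Cu(OTf)2 (5 mol %), (R,S,S)-BINOL/bis(1-phenylethyl)amine phosphoramidite (10 mol %), toluene, −30 °C
Reagents that add atoms: dimethylzinc, C[Zn]C
Why: Copper/phosphoramidite-catalysed conjugate addition of a dialkylzinc, known for 4,4-disubstituted cyclohexa-2,5-dienones: methyl should go to C6′, the only β-CH terminus, and because the two dienone faces differ only in remote ring B atoms the ligand enantiomer (matched to the face on the side of C6) fixes C6′.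

Step 7
Reactants: 10 (1R,5R,7R,6′S)-2′-[(benzyloxy)methyl]-6′-methylspiro[2-oxabicyclo[3.3.0]octane-7,1′-cyclohex-2′-ene]-3,4′-dione
Product: 12 (1R,5R,7R,5′S,6′R)-2′-[(benzyloxy)methyl]-5′-hydroxy-6′-methylspiro[2-oxabicyclo[3.3.0]octane-7,1′-cyclohex-2′-ene]-3,4′-dione, via silyl dienol ether 11 (not isolated)
Conditions: LiHMDS, TMSCl, THF, −78 °C; then mCPBA, CH2Cl2, 0 °C; then aq. citric acid
Reagents that add atoms: mCPBA, O=C(OO)c1cccc(Cl)c1; chlorotrimethylsilane, C[Si](C)(C)Cl (silyl group in 11 only)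
Why: Rubottom oxidation: kinetic deprotonation should occur at C5′ (the only α-CH2 of the ketone, more acidic than the lactone CH2), and the electron-rich C4′=C5′ bond of 11 is epoxidised anti to the adjacent C6′ methyl, which gives the trans 5′-hydroxy-6′-methyl ketone.

Step 8
Reactants: 12 (1R,5R,7R,5′S,6′R)-2′-[(benzyloxy)methyl]-5′-hydroxy-6′-methylspiro[2-oxabicyclo[3.3.0]octane-7,1′-cyclohex-2′-ene]-3,4′-dione
Product: 13 (1R,5R,7R,4′S,5′S,6′R)-2′-[(benzyloxy)methyl]-4′,5′-dihydroxy-6′-methylspiro[2-oxabicyclo[3.3.0]octane-7,1′-cyclohex-2′-en]-3-one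
Conditions: Me4NBH(OAc)3, MeCN/AcOH, −20 °C
Reagents that add atoms: none
Why: Hydroxyl-directed Evans–Saksena reduction: the C5′ alkoxyborohydride should deliver hydride to the carbonyl face syn to C5′–OH, giving the trans 4′,5′-diol with all three ring C substituents equatorial.

Step 9
Reactants: 13 (1R,5R,7R,4′S,5′S,6′R)-2′-[(benzyloxy)methyl]-4′,5′-dihydroxy-6′-methylspiro[2-oxabicyclo[3.3.0]octane-7,1′-cyclohex-2′-en]-3-one
Product: 14 bis(tert-butyldimethylsilyl) ether of 13
Conditions: TBSOTf, 2,6-lutidine, CH2Cl2, 0 °C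
Reagents that add atoms: tert-butyldimethylsilyl triflate, CC(C)(C)[Si](C)(C)OS(=O)(=O)C(F)(F)F
Why: Standard silylation protects both secondary alcohols against the strong base of step 10 and creates no stereocentre.

Step 10
Reactants: 14 bis(tert-butyldimethylsilyl) ether of 13
Product: 17 4-methylene lactone (benzyl ether; bis-TBS ether), via Mannich base 15 (not isolated), via methiodide 16 (not isolated)
Conditions: LDA, THF, −78 °C; CH2=NMe2 iodide (Eschenmoser's salt), −78 °C to rt; then MeI, MeOH, rt; then aq. NaHCO3, CH2Cl2, rt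
Reagents that add atoms: Eschenmoser's salt, C=[N+](C)C.[I-]; iodomethane, CI (methyl in 16 only)
Why: Eschenmoser methylenation: the lactone enolate (the only acidic site left) gives the Mannich base, whose methiodide loses trimethylamine on mild base treatment to give the exocyclic alkene.

Step 11
Reactants: 17 4-methylene lactone (benzyl ether; bis-TBS ether)
Product: 18 primary allylic alcohol (bis-TBS ether)
Conditions: BCl3·SMe2, CH2Cl2, 0 °C to rt
Reagents that add atoms: none
Why: Boron trichloride–dimethyl sulfide cleaves benzyl ethers by benzyl–oxygen scission under conditions that secondary TBS ethers, lactones and alkenes normally survive.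

Step 12
Reactants: 18 primary allylic alcohol (bis-TBS ether); 19 angelic acid ((Z)-2-methylbut-2-enoic acid)
Product: 20 angelate ester (bis-TBS ether)
Conditions: 2,4,6-Cl3C6H2COCl, Et3N, toluene, rt; then 18, toluene, 70 °C
Reagents that add atoms: none
Why: Yamaguchi-type acylation with the preformed mixed anhydride should esterify the single free (primary allylic) hydroxyl, and omitting DMAP limits Z to E isomerisation to the tiglate.

Step 13
Reactants: 20 angelate ester (bis-TBS ether)
Product: 21 target CNP0224912.1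
Conditions: HF·pyridine, THF/pyridine, 0 °C to rt
Reagents that add atoms: none
Why: Buffered fluoride desilylation should free the trans-diol without acyl migration, ester cleavage or conjugate addition to the α-methylene lactone.

Compound list
1 | (1R,5S)-2-oxabicyclo[3.3.0]oct-6-en-3-one | C1C(=O)O[C@@H]2CC=C[C@H]12 | starting material
2 | (1R,5R)-3-oxo-2-oxabicyclo[3.3.0]octane-7-carbaldehyde (C7 epimers, mainly exo-CHO) | C1C(=O)O[C@@H]2CC(C=O)C[C@H]12 | intermediate
3 | (1R,5R,7R)-7-(hydroxymethyl)-3-oxo-2-oxabicyclo[3.3.0]octane-7-carbaldehyde (CH2OH exo, CHO endo) | C1C(=O)O[C@@H]2C[C@@](CO)(C[C@H]12)C=O | intermediate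
4 | (1R,5R,7R)-7-[2-(benzyloxy)-1-hydroxyethyl]-7-(hydroxymethyl)-2-oxabicyclo[3.3.0]octan-3-one (carbinol epimers) | C1C(=O)O[C@@H]2C[C@@](CO)(C[C@H]12)C(O)COCc3ccccc3 | intermediate
5 | (1R,5R,7R)-7-[(benzyloxy)acetyl]-3-oxo-2-oxabicyclo[3.3.0]octane-7-carbaldehyde (CHO exo, acyl endo) | C1C(=O)O[C@@H]2C[C@@](C=O)(C[C@H]12)C(=O)COCc3ccccc3 | intermediate
6 | acetone | CC(C)=O | starting material
7 | aldol adduct: (1R,5R,7R)-7-[(benzyloxy)acetyl]-7-(1-hydroxy-3-oxobutyl)-2-oxabicyclo[3.3.0]octan-3-one (carbinol epimers) | C1C(=O)O[C@@H]2C[C@@](C(O)CC(C)=O)(C[C@H]12)C(=O)COCc3ccccc3 | intermediate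
8 | ketol: 2′-[(benzyloxy)methyl]-2′,6′-dihydroxyspiro[2-oxabicyclo[3.3.0]octane-7,1′-cyclohexane]-3,4′-dione (carbinol epimers) | C1C(=O)O[C@@H]2C[C@@]3(C[C@H]12)C(O)(COCc4ccccc4)CC(=O)CC3O | intermediate
9 | (1R,5R,7R)-2′-[(benzyloxy)methyl]spiro[2-oxabicyclo[3.3.0]octane-7,1′-cyclohexa-2′,5′-diene]-3,4′-dione (C2′ on the lactone face) | C1C(=O)O[C@@H]2C[C@@]3(C[C@H]12)C(COCc4ccccc4)=CC(=O)C=C3 | intermediate
10 | (1R,5R,7R,6′S)-2′-[(benzyloxy)methyl]-6′-methylspiro[2-oxabicyclo[3.3.0]octane-7,1′-cyclohex-2′-ene]-3,4′-dione | C1C(=O)O[C@@H]2C[C@@]3(C[C@H]12)C(COCc4ccccc4)=CC(=O)C[C@@H]3C | intermediate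
11 | silyl dienol ether: 4′-(trimethylsilyloxy)-2′,4′-diene derived from 10 | C1C(=O)O[C@@H]2C[C@@]3(C[C@H]12)C(COCc4ccccc4)=CC(O[Si](C)(C)C)=C[C@@H]3C | intermediate
12 | (1R,5R,7R,5′S,6′R)-2′-[(benzyloxy)methyl]-5′-hydroxy-6′-methylspiro[2-oxabicyclo[3.3.0]octane-7,1′-cyclohex-2′-ene]-3,4′-dione (OH trans to CH3) | C1C(=O)O[C@@H]2C[C@@]3(C[C@H]12)C(COCc4ccccc4)=CC(=O)[C@@H](O)[C@@H]3C | intermediate
13 | (1R,5R,7R,4′S,5′S,6′R)-2′-[(benzyloxy)methyl]-4′,5′-dihydroxy-6′-methylspiro[2-oxabicyclo[3.3.0]octane-7,1′-cyclohex-2′-en]-3-one (trans-diol) | C1C(=O)O[C@@H]2C[C@@]3(C[C@H]12)C(COCc4ccccc4)=C[C@H](O)[C@@H](O)[C@@H]3C | intermediate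
14 | 4′,5′-bis(tert-butyldimethylsilyl) ether of 13 | C1C(=O)O[C@@H]2C[C@@]3(C[C@H]12)C(COCc4ccccc4)=C[C@H](O[Si](C)(C)C(C)(C)C)[C@@H](O[Si](C)(C)C(C)(C)C)[C@@H]3C | intermediate
15 | Mannich base: 4-[(dimethylamino)methyl] lactone from 14 (C4 epimers) | CN(C)CC1C(=O)O[C@@H]2C[C@@]3(C[C@H]12)C(COCc4ccccc4)=C[C@H](O[Si](C)(C)C(C)(C)C)[C@@H](O[Si](C)(C)C(C)(C)C)[C@@H]3C | intermediate
16 | methiodide: 4-[(trimethylammonio)methyl] lactone iodide | C[N+](C)(C)CC1C(=O)O[C@@H]2C[C@@]3(C[C@H]12)C(COCc4ccccc4)=C[C@H](O[Si](C)(C)C(C)(C)C)[C@@H](O[Si](C)(C)C(C)(C)C)[C@@H]3C.[I-] | intermediate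
17 | 4-methylene lactone with 2′-CH2OBn and 4′,5′-bis-TBS ether | C=C1C(=O)O[C@@H]2C[C@@]3(C[C@H]12)C(COCc4ccccc4)=C[C@H](O[Si](C)(C)C(C)(C)C)[C@@H](O[Si](C)(C)C(C)(C)C)[C@@H]3C | intermediate
18 | 4-methylene lactone with 2′-CH2OH and 4′,5′-bis-TBS ether | C=C1C(=O)O[C@@H]2C[C@@]3(C[C@H]12)C(CO)=C[C@H](O[Si](C)(C)C(C)(C)C)[C@@H](O[Si](C)(C)C(C)(C)C)[C@@H]3C | intermediate
19 | angelic acid, (Z)-2-methylbut-2-enoic acid | C/C=C(/C)C(=O)O | starting material
20 | angelate ester of 18 (4′,5′-bis-TBS ether) | C=C1C(=O)O[C@@H]2C[C@@]3(C[C@H]12)C(COC(=O)/C(C)=C\C)=C[C@H](O[Si](C)(C)C(C)(C)C)[C@@H](O[Si](C)(C)C(C)(C)C)[C@@H]3C | intermediate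
21 | CNP0224912.1 | C=C1C(=O)O[C@@H]2C[C@@]3(C[C@H]12)C(COC(=O)/C(C)=C\C)=C[C@H](O)[C@@H](O)[C@@H]3C | target

Total steps: 13. Longest linear sequence: 13 steps (1 to 21).

Steps most likely to fail

Step 5 (Proposed new method). The first aldol may dehydrate to an (E)-enone that cannot reach the ketone, the amine may cleave the non-enolisable keto-aldehyde by deformylation, or ring closure may be slow at the neopentyl ketone. The fallback uses known chemistry and sets out from 5. A Still–Gennari-type Z-selective Horner–Wadsworth–Emmons olefination of the aldehyde with bis(2,2,2-trifluoroethyl) (2-oxopropyl)phosphonate (KHMDS, 18-crown-6, THF, −78 °C) gives the (Z)-enone F1, in which the methyl ketone is held cis to the quaternary carbon. An intramolecular aldol condensation of that methyl ketone onto the benzyloxymethyl ketone (pyrrolidinium acetate or p-TsOH, toluene, heat) then closes ring C and comes back to the route at 9.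

Step 6. The catalyst may discriminate poorly between the two dienone faces, which the substrate does not bias, and methyl transfer to the neopentyl β-carbon may be sluggish. The fallback sets out from 5 and builds a removable sulfur controller into the three-carbon partner. Condensation of 5 with (R)-1-(p-tolylsulfinyl)propan-2-one (piperidine/AcOH; Knoevenagel at the aldehyde, then aldol condensation at the ketone) gives the 5′-[(S)-p-tolylsulfinyl] dienone F2. Chelation-controlled conjugate addition of MeMgBr/ZnBr2 (THF, −78 °C) to this 2-sulfinyl enone gives the methyl adduct F3, the sulfoxide directing the face. Aluminium amalgam (THF/H2O) removes the sulfinyl group and comes back to the route at 10.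

Step 1. The formyl group may be placed on C6 instead of C7, and the alkene may migrate before carbonylation. The fallback sets out from 1 and fixes the position with a bulky borane. Hydroboration with 9-BBN and oxidation with NaBO3 gives the exo-alcohol F4, whose regioisomer can be removed at this stage. Dess–Martin oxidation gives the ketone F5, Wittig reaction with Ph3P=CHOMe gives the enol ether F6, and aqueous acid hydrolysis comes back to the route at 2.

Further compounds
F1 | step 5 | (1R,5R,7R)-7-[(benzyloxy)acetyl]-7-[(Z)-3-oxobut-1-enyl]-2-oxabicyclo[3.3.0]octan-3-one | C1C(=O)O[C@@H]2C[C@@](/C=C\C(C)=O)(C[C@H]12)C(=O)COCc3ccccc3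
F2 | step 6 | 2′-[(benzyloxy)methyl]-5′-[(S)-(4-methylphenyl)sulfinyl]spiro[2-oxabicyclo[3.3.0]octane-7,1′-cyclohexa-2′,5′-diene]-3,4′-dione | C1C(=O)O[C@@H]2C[C@@]3(C[C@H]12)C(COCc4ccccc4)=CC(=O)C([S@@](=O)c5ccc(C)cc5)=C3
F3 | step 6 | 2′-[(benzyloxy)methyl]-6′-methyl-5′-[(4-methylphenyl)sulfinyl]spiro[2-oxabicyclo[3.3.0]octane-7,1′-cyclohex-2′-ene]-3,4′-dione (C5′ epimers; sulfur configuration as in F2) | C1C(=O)O[C@@H]2C[C@@]3(C[C@H]12)C(COCc4ccccc4)=CC(=O)C([S@@](=O)c5ccc(C)cc5)[C@@H]3C
F4 | step 1 | (1R,5R)-7-exo-hydroxy-2-oxabicyclo[3.3.0]octan-3-one | C1C(=O)O[C@@H]2C[C@@H](O)C[C@H]12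
F5 | step 1 | (1R,5R)-2-oxabicyclo[3.3.0]octane-3,7-dione | C1C(=O)O[C@@H]2CC(=O)C[C@H]12
F6 | step 1 | (1R,5R)-7-(methoxymethylene)-2-oxabicyclo[3.3.0]octan-3-one (E/Z mixture) | C1C(=O)O[C@@H]2CC(=COC)C[C@H]12
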